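(Readings and results were computed with constants of no real substance, and the scatter is random.)

In a one-step world, each turnover takes one substrate and one partner and leaves one left-handed product. Here that picture is tried on a flask that has stopped.

| flask | left-handed substrate | right-handed substrate | partner | catalyst | temperature | remark | time |
|---|---|---|---|---|---|---|---|
| red | 32 mM | 32 mM | 128 mM | 32 µM | 35 °C | the very flask that is asked about, followed so far |  |
| green | 32 mM | 32 mM | 128 mM | 21 µM | 41 °C | run made earlier |  |
| flask | 32 mM | 32 mM | 128 mM | 32 µM | 35 °C |  | 2.0 d |

red run (percent of the left-handed substrate and right-handed substrate together charged): time / h: left-handed product / % = 4.00: 33.9; 6.00: 36.1; 10.0: 36.0; 20.0: 34.7; 30.0: 36.0; 50.0: 36.1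

green run (percent of the left-handed substrate and right-handed substrate together charged): time / min: left-handed product / % = 10.0: 10.6; 20.0: 15.5; 30.0: 18.1; 40.0: 19.2; 50.0: 20.0; 60.0: 20.3

(standard deviation of a reading: 0.5 percentage points)

- catalyst is single-handed; left-handed substrate and right-handed substrate are mirror images of each other, charged as a racemate, each of them at the stated concentration
- what is taken out of left-handed product is counted as made
- the numbers in the tables scatter by 0.5 percentage points (one standard deviation)
- additions bring no volume worth counting

- eta: at 2.0 d raise the temperature by 25 K, then wait 15 h
- alpha: at 2.0 d take out 90% of the left-handed product then present, then wait 15 h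
- zeta: change nothing and wait 15 h more
- theta: at 2.0 d add partner, 100% of the amount charged, then wait 15 h
- gamma: at 2.0 d add catalyst, 100% of the amount charged, then wait 15 h

1. left-handed product, in percent of the left-handed substrate and right-handed substrate together first charged, at 2.0 d
2. the option that brings most further left-handed product ("none" if no option brings more than 2 percentage points) (eta / alpha / zeta / theta / gamma / none)
3. left-handed product present, with what was taken out counted in, in percent of the left-handed substrate and right-handed substrate together first charged, after alpha
4. left-handed product present, with what was taken out counted in, in percent of the left-handed substrate and right-handed substrate together first charged, after zeta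

The red flask reads 36.1% at 6.00 h and 36.1% at 50.0 h, so the estimate for 2.0 d is that same plateau. The last reading is 23.1 mM of left-handed product, or 722 turnovers per catalyst. Set against the partner charged, it gives the turnover share, product made per partner charged: 0.181. The green flask, with less catalyst and more heat, gives a share of 0.102 at its last reading.

In the one-step count, the red flask stops with 63.9% of the substrate pair unreacted. This reckoning supposes that partner or catalyst has faded, and it does not choose between them. It takes a fresh full dose of that species to repeat the first run on less substrate, with the share shrinking in step with substrate, so it puts the gain from the dose at 23 percentage points. Without a dose, the reckoning keeps the red flask on its plateau.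

The weak link is treating the pair as one pool, which assumes that the mirror forms exchange. With no exchange, the reckoning leaves left-handed substrate 27.8% of its own charge, and it then puts the gain from the dose at 10 points. So the reforged estimate runs between these two figures, and its lower end stands above the margin of 2 points.

The forecast gives 35.9% now, 35.9% after alpha and 35.9% after zeta. It picks gamma, reading the stop as “a catalyst that dies”.

The asked flask gives 35.7% now, 35.7% after alpha and 35.7% after zeta. The best option is theta, which brings 23 points, while gamma brings 0 points. The forecast and the flask part on that choice.

    partner + catalyst + left-handed substrate → catalyst + left-handed product (k = 130 M⁻² s⁻¹, Ea = 42.0 kJ mol⁻¹)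
    partner + catalyst + right-handed substrate → catalyst + right-handed product (k = 12.2 M⁻² s⁻¹, Ea = 47.0 kJ mol⁻¹)
    left-handed substrate ⇌ right-handed substrate (k = 0.0989 s⁻¹, Ea = 88.0 kJ mol⁻¹)
    partner → decomposed reagent (k = 4.74 × 10⁻⁴ s⁻¹, Ea = 84.0 kJ mol⁻¹)
    (constants at 35 °C)

At 48.0 h, the asked flask holds 0% of its partner, the limiting reagent, beside 103 mM of decomposed reagent, and catalyst stands at 100% of its charge. Left-handed substrate and right-handed substrate stand level, at 30.5% and 30.5%. The share 0.181 on the pool gave 23 points, against 23 points from theta. On the neighbouring flask charged with 32 mM of partner, the same share gives 9.03%. That neighbouring flask stands at 10.3%, with 89% of its left-handed substrate left.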